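**Retrosynthetic overview**

1. Feature: ring C5–C10 carries its functional carbons C8/C9 opposite the spiro carbon C5, so it is a para-alkylphenol in disguise (para carbon = C5, C–O carbon = C8); C1 of the cyclopentane becomes an allyl terminus once C2′ is sp2.
2. Key disconnection C5–C1: spirodienone 16 ⇐ phenol allylic methyl carbonate 15 by palladium-catalysed dearomative ipso-allylation. The arene supplies the six-membered ring; the cyclopentane C1–C5 is the only ring closed in the route.
3. 15 ⇐ HWE union of aldehyde 6 (C4 from Rh-catalysed aryl addition to ethyl crotonate, then one-carbon homologation) with ketal phosphonate 10. The phenol travels as a silyl ether, because an aryl methyl ether could not be cleaved beside the carbonate and ketal.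
4. 27 ⇐ 16 by two successive conjugate reductions that tell the enone arms apart (C6 first, then C10 with oxygenation at C9), hydrogenation of the C2′ methylene, kinetic C7=C8 enol triflate, methoxycarbonylation and acid deprotection.

Key step: step 10

Numbering used throughout: C5 spiro carbon; C1 carries the side chain, C4 the methyl; C6–C10 six-membered ring with C8 the former phenol carbon; C2′ is the side-chain carbon on C1. Names of spiro compounds use this numbering.

Assumption: the sense of induction of the two chiral catalysts used on new substrates (diphosphine in step 10, iridium complex in step 14) cannot be derived from the structures; the hand written in step 10 is taken as the matched one and would be replaced by its antipode if the first run shows the opposite sense. The hand of the iridium complex that leads to 23 is assigned by a first run.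

**Route**

Step 1
Reactants: 1 [4-(tert-butyldimethylsilyloxy)phenyl]boronic acid; 2 ethyl (E)-but-2-enoate
Product: 3 ethyl (3S)-3-[4-(tert-butyldimethylsilyloxy)phenyl]butanoate
Conditions: Rh(acac)(C2H4)2 (3 mol %), (R)-BINAP (3.3 mol %), 1,4-dioxane/H2O (10:1), 100 °C
Reagents that add atoms: none
Why: Hayashi–Miyaura reaction, in which the aryl–rhodium complex of (R)-BINAP should add to the 2re face of the (E)-enoate and so set C4 as the (S) centre, the neutral medium leaving the aryl silyl ether intact.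

Step 2
Reactants: 3 ethyl (3S)-3-[4-(tert-butyldimethylsilyloxy)phenyl]butanoate
Product: 4 (3S)-3-[4-(tert-butyldimethylsilyloxy)phenyl]butanal
Conditions: iBu2AlH (1.1 equiv), CH2Cl2, −78 °C; aq. potassium sodium tartrate
Reagents that add atoms: none
Why: Partial ester reduction by iBu2AlH at −78 °C stops at the aluminium hemiacetal, which gives the aldehyde on work-up, and the β-stereocentre cannot enolise.

Step 3
Reactants: 4 (3S)-3-[4-(tert-butyldimethylsilyloxy)phenyl]butanal
Product: 6 (4S)-4-[4-(tert-butyldimethylsilyloxy)phenyl]pentanal, via enol ether 5 (not isolated)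
Conditions: Ph3P(CH2OMe)Cl (1.5 equiv), KN(SiMe3)2 (1.4 equiv), THF, 0 °C → rt; then 2 M HCl (aq), THF, rt
Reagents that add atoms: (methoxymethyl)triphenylphosphonium chloride, COC[P+](c1ccccc1)(c1ccccc1)c1ccccc1.[Cl-]; water, O
Why: Wittig methoxymethylenation followed by acid hydrolysis of the enol ether is the standard one-carbon homologation of an aldehyde, and an aryl silyl ether resists brief dilute acid.

Step 4
Reactants: 7 triethyl phosphonoacetate; 8 4-methylpent-1-en-3-one
Product: 9 ethyl 2-(diethoxyphosphoryl)-6-methyl-5-oxoheptanoate (racemic)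
Conditions: 7 (1.5 equiv), NaOEt (0.1 equiv), EtOH, 0 °C, slow addition of 8, then rt
Reagents that add atoms: none
Why: Base-catalysed Michael addition of the doubly activated methylene to the unhindered vinyl ketone, with an excess of 7 to suppress double addition.

Step 5
Reactants: 9 ethyl 2-(diethoxyphosphoryl)-6-methyl-5-oxoheptanoate
Product: 10 ethyl 2-(diethoxyphosphoryl)-4-[2-(propan-2-yl)-1,3-dioxolan-2-yl]butanoate (racemic)
Conditions: HOCH2CH2OH (3 equiv), TsOH·H2O (5 mol %), toluene, reflux, Dean–Stark trap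
Reagents that add atoms: ethylene glycol, OCCO
Why: Acid-catalysed ketalisation with azeotropic removal of water protects the isopropyl ketone against the hydride, amide-base and enolate chemistry that follows.

Step 6
Reactants: 10 ethyl 2-(diethoxyphosphoryl)-4-[2-(propan-2-yl)-1,3-dioxolan-2-yl]butanoate; 6 (4S)-4-[4-(tert-butyldimethylsilyloxy)phenyl]pentanal
Product: 12 ethyl (2E,6S)-6-[4-(tert-butyldimethylsilyloxy)phenyl]-2-{2-[2-(propan-2-yl)-1,3-dioxolan-2-yl]ethyl}hept-2-enoate (2Z isomer carried along), via sodium phosphonate 11 (not isolated)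
Conditions: NaH (1.1 equiv), THF, 0 °C; then 6, 0 °C → rt
Reagents that add atoms: none
Why: Horner–Wadsworth–Emmons olefination of an aliphatic aldehyde with an α-alkylated phosphonoacetate should give the trisubstituted enoate, mainly (E), and the geometry is immaterial because both isomers later ionise to the same equilibrating π-allyl complex.

Step 7
Reactants: 12 ethyl (2E,6S)-6-[4-(tert-butyldimethylsilyloxy)phenyl]-2-{2-[2-(propan-2-yl)-1,3-dioxolan-2-yl]ethyl}hept-2-enoate
Product: 13 (2E,6S)-6-[4-(tert-butyldimethylsilyloxy)phenyl]-2-{2-[2-(propan-2-yl)-1,3-dioxolan-2-yl]ethyl}hept-2-en-1-ol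
Conditions: iBu2AlH (2.5 equiv), CH2Cl2, −78 → −40 °C; aq. potassium sodium tartrate
Reagents that add atoms: none
Why: iBu2AlH reduces the conjugated ester in 1,2-fashion to the allylic alcohol and leaves ketal, silyl ether and alkene untouched.

Step 8
Reactants: 13 (2E,6S)-6-[4-(tert-butyldimethylsilyloxy)phenyl]-2-{2-[2-(propan-2-yl)-1,3-dioxolan-2-yl]ethyl}hept-2-en-1-ol
Product: 14 (2E,6S)-6-[4-(tert-butyldimethylsilyloxy)phenyl]-2-{2-[2-(propan-2-yl)-1,3-dioxolan-2-yl]ethyl}hept-2-en-1-yl methyl carbonate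
Conditions: ClCO2Me (1.5 equiv), pyridine (3 equiv), CH2Cl2, 0 °C
Reagents that add atoms: methyl chloroformate, COC(=O)Cl
Why: Acylation of the primary allylic alcohol installs an ionisable leaving group that delivers its own base (methoxide) in step 10.

Step 9
Reactants: 14 (2E,6S)-6-[4-(tert-butyldimethylsilyloxy)phenyl]-2-{2-[2-(propan-2-yl)-1,3-dioxolan-2-yl]ethyl}hept-2-en-1-yl methyl carbonate
Product: 15 (2E,6S)-6-(4-hydroxyphenyl)-2-{2-[2-(propan-2-yl)-1,3-dioxolan-2-yl]ethyl}hept-2-en-1-yl methyl carbonate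
Conditions: Bu4NF (1.1 equiv), AcOH (1.2 equiv), THF, 0 °C
Reagents that add atoms: none
Why: Fluoride cleaves the aryl O–Si bond within minutes at 0 °C, and acetic acid buffers the phenoxide so that the carbonate is neither transferred nor cleaved.

Step 10
Reactants: 15 (2E,6S)-6-(4-hydroxyphenyl)-2-{2-[2-(propan-2-yl)-1,3-dioxolan-2-yl]ethyl}hept-2-en-1-yl methyl carbonate
Product: 16 (1R,4S)-4-methyl-1-{4-[2-(propan-2-yl)-1,3-dioxolan-2-yl]but-1-en-2-yl}spiro[4.5]deca-6,9-dien-8-one
Conditions: Pd2(dba)3·CHCl3 (2.5 mol %), N,N′-[(1R,2R)-cyclohexane-1,2-diyl]bis[2-(diphenylphosphino)benzamide] (7.5 mol %), degassed CH2Cl2 (0.02 M), rt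
Reagents that add atoms: none
Why: Zerovalent palladium ionises the allylic carbonate to a 2-substituted π-allyl complex, CO2 is lost and the liberated methoxide deprotonates the phenol. The phenolate attacks, anti to the metal, through its para carbon at the allyl terminus that carries the tether, which forms C5–C1 and gives the cross-conjugated dienone directly; the closest known reaction type is the palladium-catalysed intramolecular ipso-Friedel–Crafts allylic alkylation of para-substituted phenols to spiro[4.5]cyclohexadienones. The cyclopentane closes in a 5-exo mode with respect to the allyl unit (attack at the internal terminus, C2′=CH2 left outside the ring), the alternative being a seven-membered ring by attack at the CH2 terminus. C1 is the only new stereocentre (C5 is not yet stereogenic): the two diastereomeric π-allyl complexes interconvert by π–σ–π through the unsubstituted CH2 terminus, and the chiral diphosphine selects the allyl face that is attacked so that C1 should end (R), trans to the C4 methyl, the benzylic methyl adding only a small bias of its own. The step needs C- over O-alkylation and ipso over ortho attack: the oxygen and the carbons ortho to it cannot reach the allyl unit through a three-carbon tether anchored para, the ring carbons next to the tether are meta to the phenolate oxygen and not nucleophilic, and high dilution suppresses O-allylation between two molecules.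

Step 11
Reactants: 16 (1R,4S)-4-methyl-1-{4-[2-(propan-2-yl)-1,3-dioxolan-2-yl]but-1-en-2-yl}spiro[4.5]deca-6,9-dien-8-one
Product: 18 (1R,4S,5R)-4-methyl-1-{4-[2-(propan-2-yl)-1,3-dioxolan-2-yl]but-1-en-2-yl}spiro[4.5]dec-9-en-8-one (C6 and C7 saturated; C9=C10 retained), via silyl dienol ether 17 (not isolated)
Conditions: (IPr)CuCl (5 mol %), NaOtBu (5 mol %), (EtO)2MeSiH (1.2 equiv), toluene, 0 °C → rt; then MeOH, K2CO3 (cat.), 0 °C
Reagents that add atoms: none
Why: Copper hydride conjugate reduction (1,4-hydrosilylation) of a cross-conjugated dienone stops after one arm because the product is held as silyl dienol ether 17, and the bulky carbene–Cu–H should enter from the dienone face turned toward C4 (whose methyl lies beside C10, leaving C6 flanked only by C4–H) and not from the face crowded by the C1 alkenyl branch, so that C6=C7 is reduced and C5 becomes (R) with the new C6 methylene syn to the side chain.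

Step 12
Reactants: 18 (1R,4S,5R)-4-methyl-1-{4-[2-(propan-2-yl)-1,3-dioxolan-2-yl]but-1-en-2-yl}spiro[4.5]dec-9-en-8-one
Product: 20 triethyl{[(1R,4S,5S)-4-methyl-1-{4-[2-(propan-2-yl)-1,3-dioxolan-2-yl]but-1-en-2-yl}spiro[4.5]dec-8-en-8-yl]oxy}silane (C8=C9 enol ether), via lithium enolate 19 (not isolated)
Conditions: Li[sBu3BH] (1.1 equiv), THF, −78 °C; then Et3SiCl (1.5 equiv), Et3N, −78 → 0 °C
Reagents that add atoms: chlorotriethylsilane, CC[Si](Cl)(CC)CC
Why: Conjugate reduction of the remaining enone by the bulky borohydride (hydride to C10, no stereocentre formed) gives the enolate regiospecifically at C8–C9, and O-silylation fixes it as the triethylsilyl enol ether.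

Step 13
Reactants: 20 triethyl{[(1R,4S,5S)-4-methyl-1-{4-[2-(propan-2-yl)-1,3-dioxolan-2-yl]but-1-en-2-yl}spiro[4.5]dec-8-en-8-yl]oxy}silane
Product: 22 (1R,4S,5S,9S)-4-methyl-1-{4-[2-(propan-2-yl)-1,3-dioxolan-2-yl]but-1-en-2-yl}-9-(triethylsilyloxy)spiro[4.5]decan-8-one, via silyloxy epoxide 21 (not isolated)
Conditions: dimethyldioxirane (1.05 equiv, acetone solution), CH2Cl2, −78 → −20 °C; then rt on silica gel to complete the silyl shift
Reagents that add atoms: dimethyldioxirane, CC1(C)OO1
Why: Rubottom oxidation, in which the dioxirane should epoxidise the electron-rich enol ether far faster than the 1,1-disubstituted alkene and from the ring face anti to the C4 methyl that overhangs the C9–C10 edge (the other flank is only C1–H), after which 1,4-silyl migration in the silyloxy epoxide gives the (9S)-silyloxy ketone with oxygen cis to C1.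

Step 14
Reactants: 22 (1R,4S,5S,9S)-4-methyl-1-{4-[2-(propan-2-yl)-1,3-dioxolan-2-yl]but-1-en-2-yl}-9-(triethylsilyloxy)spiro[4.5]decan-8-one
Product: 23 (1R,4S,5S,9S)-4-methyl-1-{(2R)-4-[2-(propan-2-yl)-1,3-dioxolan-2-yl]butan-2-yl}-9-(triethylsilyloxy)spiro[4.5]decan-8-one
Conditions: [Ir(cod)(tBu-PHOX)]BArF (2 mol %, enantiomer chosen for the drawn C2′ configuration), H2 (1 bar), CH2Cl2, 0 °C → rt
Reagents that add atoms: none
Why: Iridium–phosphinooxazoline-catalysed asymmetric hydrogenation of an unfunctionalised 1,1-disubstituted alkene, here the only C=C bond in the molecule, in which the catalyst tells the alkene faces apart through the large difference between the ring-bound sec-alkyl substituent and the primary chain and should set C2′ as (R) under catalyst control.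

Step 15
Reactants: 23 (1R,4S,5S,9S)-4-methyl-1-{(2R)-4-[2-(propan-2-yl)-1,3-dioxolan-2-yl]butan-2-yl}-9-(triethylsilyloxy)spiro[4.5]decan-8-one
Product: 25 (1R,4S,5S,9S)-4-methyl-1-{(2R)-4-[2-(propan-2-yl)-1,3-dioxolan-2-yl]butan-2-yl}-9-(triethylsilyloxy)spiro[4.5]dec-7-en-8-yl trifluoromethanesulfonate, via lithium enolate 24 (not isolated)
Conditions: LiN(iPr)2 (1.15 equiv), THF, −78 °C; then PhNTf2 (1.2 equiv), −78 → 0 °C
Reagents that add atoms: N-phenylbis(trifluoromethanesulfonimide), O=S(=O)(N(c1ccccc1)S(=O)(=O)C(F)(F)F)C(F)(F)F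
Why: Kinetic deprotonation at −78 °C removes a proton from the unhindered C7 methylene and not from the silyloxy-bearing C9 methine, so that O-triflation of the enolate gives the C7=C8 enol triflate without touching C9.

Step 16
Reactants: 25 (1R,4S,5S,9S)-4-methyl-1-{(2R)-4-[2-(propan-2-yl)-1,3-dioxolan-2-yl]butan-2-yl}-9-(triethylsilyloxy)spiro[4.5]dec-7-en-8-yl trifluoromethanesulfonate
Product: 26 methyl (1R,4S,5S,9S)-4-methyl-1-{(2R)-4-[2-(propan-2-yl)-1,3-dioxolan-2-yl]butan-2-yl}-9-(triethylsilyloxy)spiro[4.5]dec-7-ene-8-carboxylate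
Conditions: Pd(OAc)2 (5 mol %), 1,1′-bis(diphenylphosphino)ferrocene (10 mol %), Et3N (2 equiv), MeOH/DMF (1:4), CO (1 atm), 60 °C
Reagents that add atoms: carbon monoxide, [C-]#[O+]; methanol, CO
Why: Palladium-catalysed methoxycarbonylation of an enol triflate (oxidative addition, CO insertion, methanolysis of the acyl–palladium complex) installs the ester on C8 with the double bond fixed at C7=C8.

Step 17
Reactants: 26 methyl (1R,4S,5S,9S)-4-methyl-1-{(2R)-4-[2-(propan-2-yl)-1,3-dioxolan-2-yl]butan-2-yl}-9-(triethylsilyloxy)spiro[4.5]dec-7-ene-8-carboxylate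
Product: 27 methyl (1R,4S,5S,9S)-9-hydroxy-4-methyl-1-[(2R)-6-methyl-5-oxoheptan-2-yl]spiro[4.5]dec-7-ene-8-carboxylate (CNP0116894.1)
Conditions: 1 M HCl (aq)/THF (1:3), rt
Reagents that add atoms: water, O
Why: Dilute aqueous acid hydrolyses the dioxolane and the triethylsilyl ether in one operation, and the allylic alcohol is safe from ionisation because the cation would sit next to the ester-bearing carbon.

**Compound list**

1 | [4-(tert-butyldimethylsilyloxy)phenyl]boronic acid | CC(C)(C)[Si](C)(C)Oc1ccc(cc1)B(O)O | starting material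
2 | ethyl (E)-but-2-enoate | C/C=C/C(=O)OCC | starting material
3 | ethyl (3S)-3-[4-(tert-butyldimethylsilyloxy)phenyl]butanoate | C[C@H](c1ccc(O[Si](C)(C)C(C)(C)C)cc1)CC(=O)OCC | intermediate
4 | (3S)-3-[4-(tert-butyldimethylsilyloxy)phenyl]butanal | C[C@H](c1ccc(O[Si](C)(C)C(C)(C)C)cc1)CC=O | intermediate
5 | tert-butyl{4-[(2S)-5-methoxypent-4-en-2-yl]phenoxy}dimethylsilane (E/Z mixture, not isolated) | C[C@H](c1ccc(O[Si](C)(C)C(C)(C)C)cc1)CC=COC | intermediate
6 | (4S)-4-[4-(tert-butyldimethylsilyloxy)phenyl]pentanal | C[C@H](c1ccc(O[Si](C)(C)C(C)(C)C)cc1)CCC=O | intermediate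
7 | triethyl phosphonoacetate | CCOC(=O)CP(=O)(OCC)OCC | starting material
8 | 4-methylpent-1-en-3-one | C=CC(=O)C(C)C | starting material
9 | ethyl 2-(diethoxyphosphoryl)-6-methyl-5-oxoheptanoate (racemic) | CCOC(=O)C(CCC(=O)C(C)C)P(=O)(OCC)OCC | intermediate
10 | ethyl 2-(diethoxyphosphoryl)-4-[2-(propan-2-yl)-1,3-dioxolan-2-yl]butanoate (racemic) | CCOC(=O)C(CCC1(OCCO1)C(C)C)P(=O)(OCC)OCC | intermediate
11 | sodium salt of the phosphonate carbanion of 10 (not isolated) | [Na+].CCOC(=O)[C-](CCC1(OCCO1)C(C)C)P(=O)(OCC)OCC | intermediate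
12 | ethyl (2E,6S)-6-[4-(tert-butyldimethylsilyloxy)phenyl]-2-{2-[2-(propan-2-yl)-1,3-dioxolan-2-yl]ethyl}hept-2-enoate | C[C@H](c1ccc(O[Si](C)(C)C(C)(C)C)cc1)CC/C=C(/C(=O)OCC)CCC2(OCCO2)C(C)C | intermediate
13 | (2E,6S)-6-[4-(tert-butyldimethylsilyloxy)phenyl]-2-{2-[2-(propan-2-yl)-1,3-dioxolan-2-yl]ethyl}hept-2-en-1-ol | C[C@H](c1ccc(O[Si](C)(C)C(C)(C)C)cc1)CC/C=C(/CO)CCC2(OCCO2)C(C)C | intermediate
14 | (2E,6S)-6-[4-(tert-butyldimethylsilyloxy)phenyl]-2-{2-[2-(propan-2-yl)-1,3-dioxolan-2-yl]ethyl}hept-2-en-1-yl methyl carbonate | C[C@H](c1ccc(O[Si](C)(C)C(C)(C)C)cc1)CC/C=C(/COC(=O)OC)CCC2(OCCO2)C(C)C | intermediate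
15 | (2E,6S)-6-(4-hydroxyphenyl)-2-{2-[2-(propan-2-yl)-1,3-dioxolan-2-yl]ethyl}hept-2-en-1-yl methyl carbonate | C[C@H](c1ccc(O)cc1)CC/C=C(/COC(=O)OC)CCC2(OCCO2)C(C)C | intermediate
16 | (1R,4S)-4-methyl-1-{4-[2-(propan-2-yl)-1,3-dioxolan-2-yl]but-1-en-2-yl}spiro[4.5]deca-6,9-dien-8-one | O=C1C=CC2(C=C1)[C@@H](C(=C)CCC3(OCCO3)C(C)C)CC[C@@H]2C | intermediate
17 | (1R,4S,5R)-8-[diethoxy(methyl)silyloxy]-4-methyl-1-{4-[2-(propan-2-yl)-1,3-dioxolan-2-yl]but-1-en-2-yl}spiro[4.5]deca-7,9-diene (not isolated) | CCO[Si](C)(OCC)OC1=CC[C@@]2(C=C1)[C@@H](C(=C)CCC3(OCCO3)C(C)C)CC[C@@H]2C | intermediate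
18 | (1R,4S,5R)-4-methyl-1-{4-[2-(propan-2-yl)-1,3-dioxolan-2-yl]but-1-en-2-yl}spiro[4.5]dec-9-en-8-one | O=C1CC[C@@]2(C=C1)[C@@H](C(=C)CCC3(OCCO3)C(C)C)CC[C@@H]2C | intermediate
19 | lithium (1R,4S,5S)-4-methyl-1-{4-[2-(propan-2-yl)-1,3-dioxolan-2-yl]but-1-en-2-yl}spiro[4.5]dec-8-en-8-olate (not isolated) | [Li+].[O-]C1=CC[C@]2(CC1)[C@@H](C(=C)CCC3(OCCO3)C(C)C)CC[C@@H]2C | intermediate
20 | triethyl{[(1R,4S,5S)-4-methyl-1-{4-[2-(propan-2-yl)-1,3-dioxolan-2-yl]but-1-en-2-yl}spiro[4.5]dec-8-en-8-yl]oxy}silane | CC[Si](CC)(CC)OC1=CC[C@]2(CC1)[C@@H](C(=C)CCC3(OCCO3)C(C)C)CC[C@@H]2C | intermediate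
21 | (1R,4S,5S,8S,9S)-8,9-epoxy-4-methyl-1-{4-[2-(propan-2-yl)-1,3-dioxolan-2-yl]but-1-en-2-yl}-8-(triethylsilyloxy)spiro[4.5]decane, epoxide oxygen cis to C1 (not isolated) | CC[Si](CC)(CC)O[C@@]12CC[C@@]3(C[C@@H]1O2)[C@@H](C(=C)CCC4(OCCO4)C(C)C)CC[C@@H]3C | intermediate
22 | (1R,4S,5S,9S)-4-methyl-1-{4-[2-(propan-2-yl)-1,3-dioxolan-2-yl]but-1-en-2-yl}-9-(triethylsilyloxy)spiro[4.5]decan-8-one | O=C1CC[C@@]2(C[C@@H]1O[Si](CC)(CC)CC)[C@@H](C(=C)CCC3(OCCO3)C(C)C)CC[C@@H]2C | intermediate
23 | (1R,4S,5S,9S)-4-methyl-1-{(2R)-4-[2-(propan-2-yl)-1,3-dioxolan-2-yl]butan-2-yl}-9-(triethylsilyloxy)spiro[4.5]decan-8-one | O=C1CC[C@@]2(C[C@@H]1O[Si](CC)(CC)CC)[C@@H]([C@H](C)CCC3(OCCO3)C(C)C)CC[C@@H]2C | intermediate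
24 | lithium (1R,4S,5S,9S)-4-methyl-1-{(2R)-4-[2-(propan-2-yl)-1,3-dioxolan-2-yl]butan-2-yl}-9-(triethylsilyloxy)spiro[4.5]dec-7-en-8-olate (not isolated) | [Li+].[O-]C1=CC[C@@]2(C[C@@H]1O[Si](CC)(CC)CC)[C@@H]([C@H](C)CCC3(OCCO3)C(C)C)CC[C@@H]2C | intermediate
25 | (1R,4S,5S,9S)-4-methyl-1-{(2R)-4-[2-(propan-2-yl)-1,3-dioxolan-2-yl]butan-2-yl}-9-(triethylsilyloxy)spiro[4.5]dec-7-en-8-yl trifluoromethanesulfonate | O=S(=O)(OC1=CC[C@@]2(C[C@@H]1O[Si](CC)(CC)CC)[C@@H]([C@H](C)CCC3(OCCO3)C(C)C)CC[C@@H]2C)C(F)(F)F | intermediate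
26 | methyl (1R,4S,5S,9S)-4-methyl-1-{(2R)-4-[2-(propan-2-yl)-1,3-dioxolan-2-yl]butan-2-yl}-9-(triethylsilyloxy)spiro[4.5]dec-7-ene-8-carboxylate | COC(=O)C1=CC[C@@]2(C[C@@H]1O[Si](CC)(CC)CC)[C@@H]([C@H](C)CCC3(OCCO3)C(C)C)CC[C@@H]2C | intermediate
27 | methyl (1R,4S,5S,9S)-9-hydroxy-4-methyl-1-[(2R)-6-methyl-5-oxoheptan-2-yl]spiro[4.5]dec-7-ene-8-carboxylate | COC(=O)C1=CC[C@@]2(C[C@@H]1O)[C@@H]([C@H](C)CCC(=O)C(C)C)CC[C@@H]2C | target

**Step count**

Total: 17 steps. Longest linear sequence: 15 steps (1, 2, 3, 6–17); steps 4 and 5 form the two-step side branch to phosphonate 10.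

**Steps most likely to fail**

Step 10. The ligand may fail to override the substrate's own facial preference, so that the cyclopentane closes with C1 cis to the C4 methyl. O-allylation between two molecules or β-hydride loss from the π-allyl complex may also outrun the ipso attack. Fallback, an oxidative closure of the same C5–C1 bond: from 14, palladium-catalysed silylation of the allylic carbonate with hexamethyldisilane (Pd(dba)2, LiCl, DMF) would give the allyltrimethylsilane F1. Bu4NF/AcOH frees the phenol F2. PhI(OAc)2 in hexafluoroisopropanol at −20 °C then lets the γ-carbon of the allylsilane attack the para carbon of the activated phenol, which returns to 16. C1 is then under substrate control only and the epimers would be separated.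

Step 11. Hydride delivery may not discriminate between the two enone arms, or may prefer C10, because the arms differ only in the remote C1 and C4 substituents. Fallback, the complementary order of operations, which makes the other arm productive as well: from 16, the regioisomeric enone F3 (C9–C10 saturated, C6=C7 retained) is separated from 18. Kinetic α′-enolisation of F3 (LiN(iPr)2, −78 °C; C5 has no γ-hydrogen) and silylation with Et3SiCl give the cross-conjugated dienol ether F4. The dioxirane oxidation of step 13 gives the α′-silyloxy enone F5. Conjugate reduction of its C6=C7 bond (Li[sBu3BH], then NH4Cl) converges on 22.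

Step 14. Facial selectivity at the acyclic 1,1-disubstituted alkene may be poor, or iridium hydride may first isomerise the alkene toward C1 and erode both C1 and C2′. Fallback, separation in place of induction: from 22, hydrogenation over (Ph3P)3RhCl (H2 1 bar, benzene) reduces only the terminal alkene but without control and gives 23 together with the C2′ epimer F6. The two are separated by preparative chromatography and the route continues from 23.

**Further compounds**

F1 | step 10 | tert-butyldimethyl{4-[(2S,5E)-6-[(trimethylsilyl)methyl]-8-[2-(propan-2-yl)-1,3-dioxolan-2-yl]oct-5-en-2-yl]phenoxy}silane (alkene geometry immaterial) | C[C@H](c1ccc(O[Si](C)(C)C(C)(C)C)cc1)CC/C=C(/C[Si](C)(C)C)CCC2(OCCO2)C(C)C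
F2 | step 10 | 4-[(2S,5E)-6-[(trimethylsilyl)methyl]-8-[2-(propan-2-yl)-1,3-dioxolan-2-yl]oct-5-en-2-yl]phenol | C[C@H](c1ccc(O)cc1)CC/C=C(/C[Si](C)(C)C)CCC2(OCCO2)C(C)C
F3 | step 11 | (1R,4S,5S)-4-methyl-1-{4-[2-(propan-2-yl)-1,3-dioxolan-2-yl]but-1-en-2-yl}spiro[4.5]dec-6-en-8-one | O=C1C=C[C@@]2(CC1)[C@@H](C(=C)CCC3(OCCO3)C(C)C)CC[C@@H]2C
F4 | step 11 | triethyl{[(1R,4S,5S)-4-methyl-1-{4-[2-(propan-2-yl)-1,3-dioxolan-2-yl]but-1-en-2-yl}spiro[4.5]deca-6,8-dien-8-yl]oxy}silane | CC[Si](CC)(CC)OC1=CC[C@]2(C=C1)[C@@H](C(=C)CCC3(OCCO3)C(C)C)CC[C@@H]2C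
F5 | step 11 | (1R,4S,5S,9S)-4-methyl-1-{4-[2-(propan-2-yl)-1,3-dioxolan-2-yl]but-1-en-2-yl}-9-(triethylsilyloxy)spiro[4.5]dec-6-en-8-one | O=C1C=C[C@@]2(C[C@@H]1O[Si](CC)(CC)CC)[C@@H](C(=C)CCC3(OCCO3)C(C)C)CC[C@@H]2C
F6 | step 14 | (1R,4S,5S,9S)-4-methyl-1-{(2S)-4-[2-(propan-2-yl)-1,3-dioxolan-2-yl]butan-2-yl}-9-(triethylsilyloxy)spiro[4.5]decan-8-one | O=C1CC[C@@]2(C[C@@H]1O[Si](CC)(CC)CC)[C@@H]([C@@H](C)CCC3(OCCO3)C(C)C)CC[C@@H]2C
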